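## Structural features

The target is a linear C15 halogenated acetogenin acetate (numbered C1 to C15 from the alkyne end). An oxygen bridge between C9 and C13 forms a single tetrahydropyran (oxane) ring, C14–C15 is the ethyl group on C13, and the methylene C8 joins ring carbon C9 to the open chain. In the chair with both ring appendages equatorial (2,6-cis; 9R,13S), the chlorine on C10 (R) is axial and cis to the C9 arm, and the bromine on C12 (R) is equatorial and trans to the ethyl group. C9/C10 and C12/C13 are therefore adjacent stereo-pairs separated by the methylene C11. The open chain carries a second adjacent pair, the acetoxy carbon C7 (S) and the chlorinated carbon C6 (R) in an anti relationship, followed by the allylic methylene C5 and the (E)-enyne C4=C3–C2≡C1. Fragile elements are the C6 chloride (loss of HCl towards C5 would give a conjugated dienyne, and a free C7 alkoxide would close an epoxide), the two secondary ring halides, the terminal enyne, and every C7 carbonyl intermediate, which is a β-alkoxy carbonyl compound able to open the ring by retro-oxa-Michael reaction. The real difficulty is twofold: the C6/C7 pair must be set without help from the ring, which is insulated by C8, and the ring needs an axial chloride next to the ring oxygen and an equatorial bromide, each from an oxygen precursor by inversion. The plan exploits the position of C6 between the allylic methylene C5 and the oxygenated carbon C7: C5–C6 is brought in as a vinyl group inserted between a C7 group migrating from boron and the alkenyl carbon C4 of the enyne, which leaves boron on C6 exactly where chlorine is wanted.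

## Logic of the disconnections

34 ⇒ 33. The ester C–O bond of the C7 acetate is cut. An acetate would not survive the aryllithium of the chlorination or the fluoride step, so it is put on last. The gain is that no acyl group has to be carried; the demand is an acylation mild enough that no C7 alkoxide is formed next to the C6 chloride.

33 ⇒ 32. The O–Si bond at C7 and the C1–Si bond are cut together. Silicon protects the carbinol through the organolithium steps and masks the acidic alkyne proton during ate-complex formation. One reagent removes both, but the fluoride must be buffered with acid: an unbuffered fluoride would generate the C7 alkoxide beside C6–Cl (epoxide closure) and is basic enough to threaten loss of HCl towards C5.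

32 ⇒ 30. The C6–Cl bond is exchanged for a C6–B bond of opposite configuration (6R chloride from 6S boronic ester). A C–B bond is what the three-component coupling leaves at C6, and it can be replaced by chlorine with inversion, which gives the anti C6/C7 pair. The gain is that the sensitive chloride never meets vinyllithium or palladium. The demand is a polar, invertive electrophilic substitution that outruns electron transfer and loss of boron together with the C7 silyloxy group.

30 ⇒ 24 + 28 + 26. The C6–C7 and C4–C5 bonds are cut in one operation. C6 is the only stereocentre whose two carbon neighbours can be joined through a two-carbon insert, so this cut splits the molecule into the ring half with five stereocentres, a vinyl unit and the enyne. The descriptors were re-derived: 7R in 24 becomes 7S in 30 by a change of CIP priority only, which is retention. The forward step must select one face of the vinyl group against the bias of C7, keep C7 intact, and add palladium only to the alkenyl C–Br bond. Two additions to the bare plan are needed: a triflate salt to remove bromide from palladium, and halide-free 28.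

26 ⇒ 25 and 28 ⇒ 27. The C3=C4 double bond is cut, so that C4 and its bromine come from a one-carbon reagent, and the C–Li bond is traced to a C–Sn bond. Each partner becomes a one-step preparation; the demands are E geometry in 26 and absence of lithium halide in 28.

24 ⇒ 21 + 22. The C7–B bond and the O–Si bond at C7 are cut. C7 is an aldehyde carbon one reduction away from an ester, so boron and oxygen can be placed on it in one catalytic step. The demand is catalyst control of the aldehyde face (7R), a borylcopper species that ignores the secondary halides, and silylation before the free α-hydroxy boronic ester rearranges.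

21 ⇒ 19 ⇒ 18. The C7 oxidation level is traced to an ester, and the C10–Cl bond to a C10–O sulfonate of opposite configuration. The gain is that C10 is reduced to an oxygen stereocentre that a ring closure can set. The demand is an SN2 displacement with axial approach next to the ring oxygen, which is only reasonable when nothing axial sits on C12.

18 ⇒ 16 ⇒ 14 ⇒ 13. The C12–Br bond is traced to an axial C12–OH (inversion), the acetal O–CH2 bond at C12 is cut, and the O–S bond at C10 is cut. The order is the design point: bromide is introduced first, because chloride approaching C10 while C12 still carried an axial oxygen would meet a syn-axial group and the anti-periplanar ring oxygen would take over. The C10 oxygen is parked as a chloromethanesulfonate that is protecting group first and leaving group later, so no step is spent on protection alone.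

13 ⇒ 12. The ring bond C9–C10 is cut. A ketyl at C10 adding to C9 of an alkoxyacrylate sets C9 and C10 from C13 in one step and returns an acyclic precursor. The demand is a chair transition state with the ethyl group equatorial, which the axial C12 acetal oxygen must not disturb.

12 ⇒ 11 ⇒ 9 ⇒ 7 + 8. The C10 aldehyde is traced through the primary alcohol to a terminal alkene (C10=C11), and the vinylic O–C bond between the C13 oxygen and the acrylate is cut. The latent aldehyde is inert to the conjugate addition, and the acrylate arrives as a three-carbon ester. The demands are a hydroboration that leaves the acrylate alone and an oxa-Michael addition at a hindered secondary alcohol.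

7 ⇒ 1 + 2. The C12–C13 bond is cut. An alkoxyallylboration of a three-carbon aldehyde gives the syn C12/C13 oxygen pair with C13–OH free, C12–O protected and the vinyl group in place. This avoids a route through a cyclic ester that would need opening, masking and unmasking of C10. The demand is reagent control of both new stereocentres (12S,13S).

## Other disconnections considered

Alternative 1: The cut is the ring bond O–C13 together with the oxidation pattern of C10 to C13; the tetrahydropyran is seen as a ring-expanded furan.
- Forward step: the furyl carbinol A1 would be oxidised at the anode in methanol with NaBr as mediator and then treated with dilute acid in the same pot, so that the C9 hydroxyl captures the unmasked C13 ketone and the pyranone hemiketal A2 results.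
- In its favour: A1 needs only one asymmetric allylation of a furan aldehyde, electrons replace a stoichiometric oxidant, and the ring is made in one pot. Only C9 has to be bought, since C13 can later be set from it by axial hydride delivery. The allyl group can be cleaved to the same aldehyde 21.
- Against it here: A2 has oxygen at C10 and C13 but nothing at C12, which is an enone β-carbon. The equatorial bromide would need a separate oxygenation of C11=C12 and an inversion, the C10 ketone a reduction and an inversion, and the hemiketal a reduction, all under substrate control on a flexible dihydropyranone.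
- Comparison: on structure, A2 maps well onto C9, C10 and C13 but poorly onto C12. On mechanism, it is an oxidative ring expansion that forms no C–C bond and does not address the C6/C7 pair, whereas the chosen plan spends its strategic step exactly there. On step economy, the alternative is the better one up to the ring (two steps to A2 against five to 13), and the worse one afterwards, because at least seven further operations would separate A2 from 21.

Alternative 2: The cut is the pair of bonds O–C9 and C10–Cl; the six-membered ring is seen as an expanded tetrahydrofuran.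
- Forward step: in the chloromethanesulfonate A3 the ring oxygen would displace the sulfonate at C9 with inversion to give the bicyclic oxiranium salt A4. Chloride from Bu4NCl would open A4 at C10 with a second inversion, giving the fully halogenated tetrahydropyran A5.
- In its favour: the axial C10 chloride and the C9 configuration arise stereospecifically from two inversions, and the bromide is already in place. Participation of the ring oxygen, which is the main hazard of step 9 of the chosen plan, is here the productive pathway; on this point the alternative is the better one.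
- Against it here: A3 already holds four stereocentres on a tetrahydrofuran and is longer to make than 13. Chloride can also open A4 at C9 or displace the sulfonate of A3 directly, so the outcome rests on a regiochemical preference. A5 carries C7 as a silyl ether, two steps from the aldehyde.
- Comparison: on structure, A5 is the equal of 19 in its halogen pattern. On mechanism, one cationic rearrangement replaces two separate SN2 displacements. On step economy, the alternative would be longer before the ring and one step longer after it, and it needs the same coupling for C6/C7 as the chosen plan.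

Alternative 3: The cut is the ring bond C9–C10.
- Forward step: SmI2 in THF–methanol would reduce the aldehyde of A6 to a ketyl that adds 6-exo-trig to C9 of the (E)-β-alkoxyacrylate and gives the 2,6-cis-2,3-trans hydroxy ester A7.
- In its favour: one step closes the ring and sets C9 and C10 from C13 through a well-understood chair, with simple reagents. It is the same reaction as step 5 of the chosen plan (12 → 13), which uses it as a supporting step with an acetal in place of the silyl ether at the C12 oxygen. On ring construction the two plans are therefore equal.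
- Against it as the strategy-bearing step: it settles only the ring and leaves the remote C6/C7 pair and the enyne to linear chain extension. In A7 the free C10 hydroxyl invites chlorination before bromination, where the axial approach to C10 would pass the axial C12 silyloxy group; the chosen plan reverses that order (steps 6 to 9). Preparing A6 by asymmetric dihydroxylation needs about two more oxidation-state adjustments than the preparation of 12.
- Comparison: on structure and mechanism of the ring closure there is no difference. The alternative is the better one in that it relies only on long-established reactivity, whereas step 14 is untested on this substrate class. On step economy the chosen plan should be shorter, because it brings in C1 to C6 convergently in one step.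

Key step: step 14

Assumption: the facial senses reported for simple substrates are taken to carry over, so (S)-DTBM-SEGPHOS is written for the 7R boronic ester and (Rp,Rp)-Mandyphos for the 6S boronic ester; if a model reaction shows the opposite sense, the antipodal ligand is used and nothing else changes.

Assumption: allyl methoxymethyl ether 1 is treated as a purchasable starting material (it is otherwise one step from allyl alcohol and dimethoxymethane).

## Route

Step 1
Reactants: 1 allyl methoxymethyl ether [3-(methoxymethoxy)prop-1-ene]; 2 propanal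
Product: 7 (3S,4S)-4-(methoxymethoxy)hex-5-en-3-ol, via lithiated allyl ether 3 (not isolated), via methoxyborate complex 4 (not isolated), via Z-alkoxyallylborane 5 (not isolated), via borinate adduct 6 (not isolated)
Conditions: s-BuLi, THF, −78 °C; (+)-Ipc2BOMe; BF3·OEt2; 2, −78 °C; then NaOH, H2O2, 0 °C → rt
Reagents that add atoms: none
Why: Brown alkoxyallylboration: the chelated Z-allyl anion is borylated at its terminal carbon, and the chair transition state with the ethyl group equatorial gives the syn C12/C13 pair, while the isopinocampheyl groups derived from (−)-α-pinene select the aldehyde face that leads to 13S (C3 of the hexenol). The product has C13–OH free, the C12 oxygen protected and a vinyl group that is the latent C10 aldehyde.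

Step 2
Reactants: 7 (3S,4S)-4-(methoxymethoxy)hex-5-en-3-ol; 8 ethyl propiolate
Product: 9 ethyl (2E)-3-{[(3S,4S)-4-(methoxymethoxy)hex-5-en-3-yl]oxy}prop-2-enoate
Conditions: 8 (1.5 equiv), N-methylmorpholine, CH2Cl2, rt
Reagents that add atoms: none
Why: Amine-catalysed oxa-Michael addition of a secondary alcohol to a propiolate ester; protonation of the zwitterionic allenolate gives the (E)-β-alkoxyacrylate, and no stereocentre is touched.

Step 3
Reactants: 9 ethyl (2E)-3-{[(3S,4S)-4-(methoxymethoxy)hex-5-en-3-yl]oxy}prop-2-enoate
Product: 11 ethyl (2E)-3-{[(3S,4S)-6-hydroxy-4-(methoxymethoxy)hexan-3-yl]oxy}prop-2-enoate, via B-alkyl-9-BBN adduct 10 (not isolated)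
Conditions: 9-BBN, THF, 0 °C → rt; then NaBO3·4H2O, H2O, rt
Reagents that add atoms: sodium perborate tetrahydrate, [Na+].[Na+].O[B-]1(O)OO[B-](O)(O)OO1.O.O.O.O.O.O
Why: Anti-Markovnikov hydroboration–oxidation: the hindered borane takes the monosubstituted alkene much faster than the electron-poor disubstituted acrylate double bond and does not reduce esters. Perborate oxidises the C–B bond near neutral pH, so the acrylate is not hydrolysed.

Step 4
Reactants: 11 ethyl (2E)-3-{[(3S,4S)-6-hydroxy-4-(methoxymethoxy)hexan-3-yl]oxy}prop-2-enoate
Product: 12 ethyl (2E)-3-{[(3S,4S)-4-(methoxymethoxy)-6-oxohexan-3-yl]oxy}prop-2-enoate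
Conditions: Dess–Martin periodinane, CH2Cl2, 0 °C → rt
Reagents that add atoms: none
Why: Dess–Martin oxidation of a primary alcohol under non-basic conditions, so the β-alkoxy aldehyde should not eliminate; it is used without chromatography.

Step 5
Reactants: 12 ethyl (2E)-3-{[(3S,4S)-4-(methoxymethoxy)-6-oxohexan-3-yl]oxy}prop-2-enoate
Product: 13 ethyl 2-[(2R,3S,5S,6S)-6-ethyl-3-hydroxy-5-(methoxymethoxy)oxan-2-yl]acetate
Conditions: SmI2 (2.5 equiv), MeOH (3 equiv), THF, 0 °C
Reagents that add atoms: none
Why: Samarium ketyl–olefin reductive cyclisation (6-exo-trig) of an aldehyde onto a β-alkoxyacrylate: the C10 ketyl adds to C9 through a chair in which the ethyl group and the (E)-acrylate are equatorial and samarium bridges the ketyl oxygen and the ester carbonyl. This should place H9 cis to H13 (2,6-cis) and the C10 hydroxyl trans to the acetate arm; the C12 acetal oxygen is axial, as fixed in step 1.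

Step 6
Reactants: 13 ethyl 2-[(2R,3S,5S,6S)-6-ethyl-3-hydroxy-5-(methoxymethoxy)oxan-2-yl]acetate
Product: 14 ethyl 2-[(2R,3S,5S,6S)-3-{[(chloromethyl)sulfonyl]oxy}-6-ethyl-5-(methoxymethoxy)oxan-2-yl]acetate
Conditions: ClCH2SO2Cl, pyridine, CH2Cl2, 0 °C
Reagents that add atoms: chloromethanesulfonyl chloride, ClCS(=O)(=O)Cl
Why: Sulfonylation of the equatorial C10 alcohol with retention; the chloromethanesulfonate protects this oxygen through steps 7 and 8 and is the leaving group of step 9, so no separate protecting group is spent.

Step 7
Reactants: 14 ethyl 2-[(2R,3S,5S,6S)-3-{[(chloromethyl)sulfonyl]oxy}-6-ethyl-5-(methoxymethoxy)oxan-2-yl]acetate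
Product: 16 ethyl 2-[(2R,3S,5S,6S)-3-{[(chloromethyl)sulfonyl]oxy}-6-ethyl-5-hydroxyoxan-2-yl]acetate, via bromomethyl ether 15 (not isolated)
Conditions: Me2BBr, CH2Cl2, −78 °C; then THF, aq. NaHCO3, 0 °C
Reagents that add atoms: none
Why: Bromoborane cleavage of a methoxymethyl ether: boron binds the terminal methoxy oxygen, bromide opens the acetal at −78 °C and the bromomethyl ether is hydrolysed on work-up. At this temperature the ester, the ring ether and the sulfonate should not be attacked, and C12 keeps its configuration.

Step 8
Reactants: 16 ethyl 2-[(2R,3S,5S,6S)-3-{[(chloromethyl)sulfonyl]oxy}-6-ethyl-5-hydroxyoxan-2-yl]acetate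
Product: 18 ethyl 2-[(2R,3S,5R,6S)-5-bromo-3-{[(chloromethyl)sulfonyl]oxy}-6-ethyloxan-2-yl]acetate, via C12 triflate 17 (not isolated)
Conditions: Tf2O, pyridine, CH2Cl2, −20 °C; cold aq. work-up; Bu4NBr, toluene, 0 °C → rt
Reagents that add atoms: tetrabutylammonium bromide, CCCC[N+](CCCC)(CCCC)CCCC.[Br-]
Why: SN2 displacement of an axial secondary triflate by bromide with inversion gives the equatorial C12 bromide trans to the ethyl group; the nucleophile approaches the face that carries no syn-axial group. The triflate should react orders of magnitude faster than the equatorial C10 sulfonate, whose backside is screened as long as C12 carries an axial substituent.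

Step 9
Reactants: 18 ethyl 2-[(2R,3S,5R,6S)-5-bromo-3-{[(chloromethyl)sulfonyl]oxy}-6-ethyloxan-2-yl]acetate
Product: 19 ethyl 2-[(2R,3R,5R,6S)-5-bromo-3-chloro-6-ethyloxan-2-yl]acetate
Conditions: LiCl, DMF, 40 °C
Reagents that add atoms: lithium chloride, [Li+].[Cl-]
Why: SN2 displacement of the equatorial chloromethanesulfonate by chloride with inversion gives the axial C10 chloride cis to the C9 arm; after step 8 the axial line of approach meets only hydrogen on C12. An equatorial leaving group has no anti-periplanar hydrogen, so E2 is disfavoured, and the sulfonate should be displaced well below the temperature at which the C12 bromide exchanges.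

Step 10
Reactants: 19 ethyl 2-[(2R,3R,5R,6S)-5-bromo-3-chloro-6-ethyloxan-2-yl]acetate
Product: 21 2-[(2R,3R,5R,6S)-5-bromo-3-chloro-6-ethyloxan-2-yl]acetaldehyde, via aluminium hemiacetal 20 (not isolated)
Conditions: i-Bu2AlH (1.1 equiv), CH2Cl2, −78 °C; MeOH, then aq. potassium sodium tartrate
Reagents that add atoms: none
Why: Partial reduction of an ester by diisobutylaluminium hydride: the tetrahedral aluminium hemiacetal is stable at −78 °C and releases the aldehyde only on work-up. Secondary alkyl halides are inert to the reagent at this temperature, and the neutral work-up avoids retro-oxa-Michael opening.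

Step 11
Reactants: 21 2-[(2R,3R,5R,6S)-5-bromo-3-chloro-6-ethyloxan-2-yl]acetaldehyde; 22 bis(pinacolato)diboron
Product: 24 tert-butyl{(1R)-2-[(2R,3R,5R,6S)-5-bromo-3-chloro-6-ethyloxan-2-yl]-1-(4,4,5,5-tetramethyl-1,3,2-dioxaborolan-2-yl)ethoxy}dimethylsilane, via α-hydroxy boronic ester 23 (not isolated)
Conditions: CuCl (5 mol %), (S)-DTBM-SEGPHOS (5 mol %), KO-t-Bu (10 mol %), 22 (1.1 equiv), MeOH (2 equiv), THF, 0 °C; volatiles removed; 2,6-lutidine, TBSOTf, CH2Cl2, −78 → 0 °C
Reagents that add atoms: tert-butyldimethylsilyl triflate, CC(C)(C)[Si](C)(C)OS(=O)(=O)C(F)(F)F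
Why: Copper-catalysed enantioselective nucleophilic borylation of an aliphatic aldehyde: the bisphosphine–borylcopper species adds boron to the Re face of C7 (catalyst control, 7R), and methanol releases the α-hydroxy boronic ester and regenerates the copper alkoxide. Immediate O-silylation at low temperature prevents the boron-to-oxygen shift to which the free α-hydroxy boronic ester is prone. Insertion of the aldehyde into Cu–B is much faster than attack of borylcopper on a hindered secondary halide, and with only catalytic alkoxide that side reaction cannot turn over.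

Step 12
Reactants: 25 3-(trimethylsilyl)prop-2-ynal
Product: 26 (E)-(4-bromobut-3-en-1-yn-1-yl)trimethylsilane
Conditions: CrBr2 (6 equiv), CHBr3 (2 equiv), THF, 0 °C → rt
Reagents that add atoms: bromoform, BrC(Br)Br
Why: Takai haloolefination: the geminal dichromium species formed from bromoform adds to the aldehyde, and anti elimination gives the (E)-alkenyl bromide. Chromium dibromide is used so that no alkenyl chloride arises by halide exchange; the minor Z isomer is removed before the coupling.

Step 13
Reactants: 27 tetravinyltin
Product: 28 vinyllithium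
Conditions: n-BuLi (4 equiv), pentane, rt; solid collected, washed with pentane, dissolved in THF and titrated
Reagents that add atoms: n-butyllithium, [Li]CCCC
Why: Tin–lithium exchange; vinyllithium precipitates from pentane while tetrabutyltin stays in solution, which gives the halide-free reagent that the palladium step needs.

Step 14
Reactants: 24 tert-butyl{(1R)-2-[(2R,3R,5R,6S)-5-bromo-3-chloro-6-ethyloxan-2-yl]-1-(4,4,5,5-tetramethyl-1,3,2-dioxaborolan-2-yl)ethoxy}dimethylsilane; 28 vinyllithium; 26 (E)-(4-bromobut-3-en-1-yn-1-yl)trimethylsilane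
Product: 30 tert-butyl({(2S,3S,5E)-1-[(2R,3R,5R,6S)-5-bromo-3-chloro-6-ethyloxan-2-yl]-3-(4,4,5,5-tetramethyl-1,3,2-dioxaborolan-2-yl)-8-(trimethylsilyl)oct-5-en-7-yn-2-yl}oxy)dimethylsilane, via lithium vinylboronate complex 29 (not isolated)
Conditions: 24, 28 (1.0 equiv), THF, −78 → 0 °C; then Pd(OAc)2 (3 mol %), (Rp,Rp)-Mandyphos [a bis(diarylphosphino)bis(α-dimethylaminobenzyl)ferrocene] (3.6 mol %), KOTf (2 equiv), 26 (1.2 equiv), THF, 45 °C
Reagents that add atoms: none
Why: Proposed new method: the closest known reaction type is the palladium-catalysed enantioselective conjunctive cross-coupling of vinylboron ate complexes with alkenyl electrophiles, which has not been shown with an α-silyloxyalkyl migrating group or an enynyl bromide; the reasoning is that α-oxygenated secondary alkyl groups migrate readily in other 1,2-metallate shifts and that the enynyl bromide is simply an electron-poor alkenyl bromide. Vinyllithium adds to boron of 24 to give the four-coordinate complex 29; zerovalent palladium inserts into the alkenyl C–Br bond of 26 and KOTf removes bromide as KBr, leaving a cationic divalent alkenylpalladium that binds the vinyl group of 29. This π-activation triggers the 1,2-shift of C7 from boron to C6 anti to palladium, with retention at C7, and reductive elimination from the resulting C5–Pd–C4 species forms the C4–C5 bond and returns zerovalent palladium. No ring is closed. The one new stereocentre, C6 (S), is set by the chiral bisphosphine, which selects the face of the vinyl group on which palladium binds, so the neighbouring C7 centre only has to be overridden. The step needs three selectivities: metallate shift rather than direct vinyl transfer (secured by the bidentate ligand and a halide-free cationic palladium), oxidative addition at the sp2 C–Br bond only (the secondary alkyl bromide and chlorides should not react with a bisphosphine–palladium catalyst at 45 °C), and survival of the β-silyloxy boronic ester (once formed it is neutral and three-coordinate, so it has no driving force for β-elimination).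

Step 15
Reactants: 30 tert-butyl({(2S,3S,5E)-1-[(2R,3R,5R,6S)-5-bromo-3-chloro-6-ethyloxan-2-yl]-3-(4,4,5,5-tetramethyl-1,3,2-dioxaborolan-2-yl)-8-(trimethylsilyl)oct-5-en-7-yn-2-yl}oxy)dimethylsilane
Product: 32 tert-butyl({(2S,3R,5E)-1-[(2R,3R,5R,6S)-5-bromo-3-chloro-6-ethyloxan-2-yl]-3-chloro-8-(trimethylsilyl)oct-5-en-7-yn-2-yl}oxy)dimethylsilane, via aryl boronate complex 31 (not isolated)
Conditions: 3,5-(CF3)2C6H3Br, n-BuLi, THF, −78 °C; 30, −78 °C; then trichloroisocyanuric acid, MeCN, −78 → 0 °C
Reagents that add atoms: trichloroisocyanuric acid, O=C1N(Cl)C(=O)N(Cl)C(=O)N1Cl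
Why: Stereoinvertive electrophilic chlorination of a secondary boronic ester through its aryl boronate complex: the electron-poor aryllithium makes boron four-coordinate and electrophilic chlorine attacks C6 on the face opposite boron (SE2 with inversion), turning 6S–B into 6R–Cl, anti to the C7 oxygen. The bis(trifluoromethyl)phenyl group suppresses single-electron transfer and aryl migration, and the low temperature should keep the silyloxy group from leaving together with boron.

Step 16
Reactants: 32 tert-butyl({(2S,3R,5E)-1-[(2R,3R,5R,6S)-5-bromo-3-chloro-6-ethyloxan-2-yl]-3-chloro-8-(trimethylsilyl)oct-5-en-7-yn-2-yl}oxy)dimethylsilane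
Product: 33 (2S,3R,5E)-1-[(2R,3R,5R,6S)-5-bromo-3-chloro-6-ethyloxan-2-yl]-3-chlorooct-5-en-7-yn-2-ol
Conditions: Bu4NF (3 equiv), AcOH (3 equiv), THF, 0 °C → rt
Reagents that add atoms: none
Why: Fluoride cleavage of the silyl ether and of the alkynyl C–Si bond in one operation; acetic acid protonates the C7 alkoxide and the acetylide as they form, so the chlorohydrin cannot close to an epoxide and the medium is too weakly basic to remove HCl towards C5.

Step 17
Reactants: 33 (2S,3R,5E)-1-[(2R,3R,5R,6S)-5-bromo-3-chloro-6-ethyloxan-2-yl]-3-chlorooct-5-en-7-yn-2-ol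
Product: 34 (2S,3R,5E)-1-[(2R,3R,5R,6S)-5-bromo-3-chloro-6-ethyloxan-2-yl]-3-chlorooct-5-en-7-yn-2-yl acetate
Conditions: Ac2O, pyridine, DMAP (cat.), CH2Cl2, 0 °C → rt
Reagents that add atoms: acetic anhydride, CC(=O)OC(C)=O
Why: Acyl transfer to a secondary alcohol under weakly basic conditions; no stereocentre is involved and pyridine is too weak a base to cause epoxide closure or dehydrochlorination.

## Compound list

1 | allyl methoxymethyl ether [3-(methoxymethoxy)prop-1-ene] | C=CCOCOC | starting material
2 | propanal | CCC=O | starting material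
3 | [(2Z)-3-(methoxymethoxy)prop-2-en-1-yl]lithium (chelated Z-allyl anion, drawn in its terminal σ-form) | COCO/C=C\C[Li] | intermediate
4 | lithium methoxy[(2Z)-3-(methoxymethoxy)prop-2-en-1-yl]bis(isopinocampheyl)borate (isopinocampheyl groups from (−)-α-pinene) | [Li+].COCO/C=C\C[B-](OC)([C@H]1C[C@H]2C[C@@H]([C@@H]1C)C2(C)C)[C@H]1C[C@H]2C[C@@H]([C@@H]1C)C2(C)C | intermediate
5 | [(2Z)-3-(methoxymethoxy)prop-2-en-1-yl]bis(isopinocampheyl)borane (isopinocampheyl groups from (−)-α-pinene) | COCO/C=C\CB([C@H]1C[C@H]2C[C@@H]([C@@H]1C)C2(C)C)[C@H]1C[C@H]2C[C@@H]([C@@H]1C)C2(C)C | intermediate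
6 | (3S,4S)-4-(methoxymethoxy)hex-5-en-3-yl bis(isopinocampheyl)borinate | CC[C@H](OB([C@H]1C[C@H]2C[C@@H]([C@@H]1C)C2(C)C)[C@H]1C[C@H]2C[C@@H]([C@@H]1C)C2(C)C)[C@@H](OCOC)C=C | intermediate
7 | (3S,4S)-4-(methoxymethoxy)hex-5-en-3-ol | CC[C@H](O)[C@@H](OCOC)C=C | intermediate
8 | ethyl propiolate | C#CC(=O)OCC | starting material
9 | ethyl (2E)-3-{[(3S,4S)-4-(methoxymethoxy)hex-5-en-3-yl]oxy}prop-2-enoate | CC[C@H](O/C=C/C(=O)OCC)[C@@H](OCOC)C=C | intermediate
10 | ethyl (2E)-3-{[(3S,4S)-6-(9-borabicyclo[3.3.1]nonan-9-yl)-4-(methoxymethoxy)hexan-3-yl]oxy}prop-2-enoate | CC[C@H](O/C=C/C(=O)OCC)[C@@H](OCOC)CCB1C2CCCC1CCC2 | intermediate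
11 | ethyl (2E)-3-{[(3S,4S)-6-hydroxy-4-(methoxymethoxy)hexan-3-yl]oxy}prop-2-enoate | CC[C@H](O/C=C/C(=O)OCC)[C@@H](OCOC)CCO | intermediate
12 | ethyl (2E)-3-{[(3S,4S)-4-(methoxymethoxy)-6-oxohexan-3-yl]oxy}prop-2-enoate | CC[C@H](O/C=C/C(=O)OCC)[C@@H](OCOC)CC=O | intermediate
13 | ethyl 2-[(2R,3S,5S,6S)-6-ethyl-3-hydroxy-5-(methoxymethoxy)oxan-2-yl]acetate | CCOC(=O)C[C@H]1O[C@@H](CC)[C@@H](OCOC)C[C@@H]1O | intermediate
14 | ethyl 2-[(2R,3S,5S,6S)-3-{[(chloromethyl)sulfonyl]oxy}-6-ethyl-5-(methoxymethoxy)oxan-2-yl]acetate | CCOC(=O)C[C@H]1O[C@@H](CC)[C@@H](OCOC)C[C@@H]1OS(=O)(=O)CCl | intermediate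
15 | ethyl 2-[(2R,3S,5S,6S)-5-(bromomethoxy)-3-{[(chloromethyl)sulfonyl]oxy}-6-ethyloxan-2-yl]acetate | CCOC(=O)C[C@H]1O[C@@H](CC)[C@@H](OCBr)C[C@@H]1OS(=O)(=O)CCl | intermediate
16 | ethyl 2-[(2R,3S,5S,6S)-3-{[(chloromethyl)sulfonyl]oxy}-6-ethyl-5-hydroxyoxan-2-yl]acetate | CCOC(=O)C[C@H]1O[C@@H](CC)[C@@H](O)C[C@@H]1OS(=O)(=O)CCl | intermediate
17 | ethyl 2-[(2R,3S,5S,6S)-3-{[(chloromethyl)sulfonyl]oxy}-6-ethyl-5-{[(trifluoromethyl)sulfonyl]oxy}oxan-2-yl]acetate | CCOC(=O)C[C@H]1O[C@@H](CC)[C@@H](OS(=O)(=O)C(F)(F)F)C[C@@H]1OS(=O)(=O)CCl | intermediate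
18 | ethyl 2-[(2R,3S,5R,6S)-5-bromo-3-{[(chloromethyl)sulfonyl]oxy}-6-ethyloxan-2-yl]acetate | CCOC(=O)C[C@H]1O[C@@H](CC)[C@H](Br)C[C@@H]1OS(=O)(=O)CCl | intermediate
19 | ethyl 2-[(2R,3R,5R,6S)-5-bromo-3-chloro-6-ethyloxan-2-yl]acetate | CCOC(=O)C[C@H]1O[C@@H](CC)[C@H](Br)C[C@H]1Cl | intermediate
20 | diisobutylaluminium hemiacetal of 19 (new hemiacetal carbon of undefined configuration) | CCOC(O[Al](CC(C)C)CC(C)C)C[C@H]1O[C@@H](CC)[C@H](Br)C[C@H]1Cl | intermediate
21 | 2-[(2R,3R,5R,6S)-5-bromo-3-chloro-6-ethyloxan-2-yl]acetaldehyde | O=CC[C@H]1O[C@@H](CC)[C@H](Br)C[C@H]1Cl | intermediate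
22 | bis(pinacolato)diboron | CC1(C)OB(OC1(C)C)B1OC(C)(C)C(C)(C)O1 | starting material
23 | (1R)-2-[(2R,3R,5R,6S)-5-bromo-3-chloro-6-ethyloxan-2-yl]-1-(4,4,5,5-tetramethyl-1,3,2-dioxaborolan-2-yl)ethan-1-ol | CC1(C)OB(OC1(C)C)[C@H](C[C@H]2O[C@@H](CC)[C@H](Br)C[C@H]2Cl)O | intermediate
24 | tert-butyl{(1R)-2-[(2R,3R,5R,6S)-5-bromo-3-chloro-6-ethyloxan-2-yl]-1-(4,4,5,5-tetramethyl-1,3,2-dioxaborolan-2-yl)ethoxy}dimethylsilane | CC1(C)OB(OC1(C)C)[C@H](C[C@H]2O[C@@H](CC)[C@H](Br)C[C@H]2Cl)O[Si](C)(C)C(C)(C)C | intermediate
25 | 3-(trimethylsilyl)prop-2-ynal | C[Si](C)(C)C#CC=O | starting material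
26 | (E)-(4-bromobut-3-en-1-yn-1-yl)trimethylsilane | Br/C=C/C#C[Si](C)(C)C | intermediate
27 | tetravinyltin | C=C[Sn](C=C)(C=C)C=C | starting material
28 | vinyllithium | [Li]C=C | intermediate
29 | lithium vinylboronate complex of 24 (vinyl, pinacolato and the C7 alkyl group on four-coordinate boron) | [Li+].C=C[B-]1(OC(C)(C)C(C)(C)O1)[C@H](C[C@H]2O[C@@H](CC)[C@H](Br)C[C@H]2Cl)O[Si](C)(C)C(C)(C)C | intermediate
30 | tert-butyl({(2S,3S,5E)-1-[(2R,3R,5R,6S)-5-bromo-3-chloro-6-ethyloxan-2-yl]-3-(4,4,5,5-tetramethyl-1,3,2-dioxaborolan-2-yl)-8-(trimethylsilyl)oct-5-en-7-yn-2-yl}oxy)dimethylsilane | C[Si](C)(C)C#C/C=C/C[C@H](B1OC(C)(C)C(C)(C)O1)[C@H](C[C@H]2O[C@@H](CC)[C@H](Br)C[C@H]2Cl)O[Si](C)(C)C(C)(C)C | intermediate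
31 | lithium [3,5-bis(trifluoromethyl)phenyl]boronate complex of 30 | [Li+].C[Si](C)(C)C#C/C=C/C[C@H]([B-]1(OC(C)(C)C(C)(C)O1)c1cc(cc(c1)C(F)(F)F)C(F)(F)F)[C@H](C[C@H]2O[C@@H](CC)[C@H](Br)C[C@H]2Cl)O[Si](C)(C)C(C)(C)C | intermediate
32 | tert-butyl({(2S,3R,5E)-1-[(2R,3R,5R,6S)-5-bromo-3-chloro-6-ethyloxan-2-yl]-3-chloro-8-(trimethylsilyl)oct-5-en-7-yn-2-yl}oxy)dimethylsilane | C[Si](C)(C)C#C/C=C/C[C@@H](Cl)[C@H](C[C@H]1O[C@@H](CC)[C@H](Br)C[C@H]1Cl)O[Si](C)(C)C(C)(C)C | intermediate
33 | (2S,3R,5E)-1-[(2R,3R,5R,6S)-5-bromo-3-chloro-6-ethyloxan-2-yl]-3-chlorooct-5-en-7-yn-2-ol | C#C/C=C/C[C@@H](Cl)[C@H](C[C@H]1O[C@@H](CC)[C@H](Br)C[C@H]1Cl)O | intermediate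
34 | (2S,3R,5E)-1-[(2R,3R,5R,6S)-5-bromo-3-chloro-6-ethyloxan-2-yl]-3-chlorooct-5-en-7-yn-2-yl acetate (CNP0194255.2; 6R,7S,9R,10R,12R,13S in chain numbering) | C#C/C=C/C[C@@H](Cl)[C@H](C[C@H]1O[C@@H](CC)[C@H](Br)C[C@H]1Cl)OC(C)=O | target

## Step count and least certain steps

Total step count: 17. Longest linear sequence: 15 (steps 1 to 11 and 14 to 17); steps 12 and 13 are one-step preparations of the other two coupling partners.

Step 14 (key step). What may go wrong: the 1,2-shift of the hindered, α-oxygenated secondary group may be slow, so that direct vinyl transfer to palladium takes over; bromide may inhibit the catalyst despite the triflate salt; catalyst control of the vinyl face may be eroded by a mismatched C7 centre; or any remaining ate complex may lose boron and the silyloxy group. Fallback with known chemistry, setting out from 24 and returning at 33: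
- but-3-en-1-yl 2,4,6-triisopropylbenzoate F1 is lithiated α to oxygen with s-BuLi and (+)-sparteine at −78 °C (the enantiomer expected to give the R-configured lithio species and hence 6S after the invertive shift);
- 24 is added and warming induces the reagent-controlled 1,2-shift of C7 with loss of the benzoate (lithiation–borylation homologation), giving the allyl boronic ester F2;
- chlorination exactly as in step 15 gives the allyl chloride F3;
- cross-metathesis with crotonaldehyde (Hoveyda–Grubbs second-generation catalyst) gives the (E)-enal F4;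
- Colvin homologation with lithiated trimethylsilyldiazomethane at −78 °C gives the silyl-protected terminal enyne F5;
- the silyl ether of F5 is cleaved as in step 16.

Step 11. What may go wrong: reaction of borylcopper with the C12 bromide, which would stop the catalyst; alkoxide-induced retro-oxa-Michael opening at C9; insufficient catalyst control next to the β-oxygen stereocentre; or rearrangement of the α-hydroxy boronic ester before silylation. Fallback that changes the order of events so that borylcopper never meets a C–Br bond, setting out from 14 and returning at 24: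
- 14 is reduced with i-Bu2AlH at −78 °C to the aldehyde F6;
- F6 is borylated and silylated as in step 11 to the boronic ester F7;
- the acetal is cleaved with Me2BBr to the C12 alcohol F8;
- Tf2O and pyridine followed by Bu4NBr give the bromide F9;
- LiCl in DMF displaces the sulfonate.

Step 15. What may go wrong: loss of stereospecificity through electron transfer from the ate complex to the chlorinating agent, elimination of boron together with the C7 silyloxy group, or chlorination of the enyne. Fallback, setting out from 30 and returning at 32: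
- the boronic ester is oxidised with NaBO3·4H2O with retention to the 6S alcohol F10;
- F10 is chlorinated with inversion under Appel conditions (CCl4, P(n-Oct)3, toluene, 60 °C).

Step 9. What may go wrong: participation of the ring oxygen, which lies anti-periplanar to the equatorial leaving group, leading to substitution with retention or to ring contraction; slow substitution; or chloride exchange at C12. Fallback, setting out from 13 and returning at 19:
- the C10 alcohol is acetylated (Ac2O, pyridine) to F11;
- the acetal is cleaved with Me2BBr to the alcohol F12;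
- Tf2O and pyridine followed by Bu4NBr give the bromo acetate F13;
- acid ethanolysis (HCl in EtOH) frees the bromo alcohol F14;
- F14 is chlorinated with inversion as its alkoxyphosphonium salt (CCl4, P(n-Oct)3, toluene, 70 °C).

Step 12. What may go wrong: incomplete E selectivity of the haloolefination with a conjugated ynal, which would carry a Z-enyne into the target, and halide scrambling. Fallback, setting out from 25 and returning at 26:
- Colvin homologation (lithiated trimethylsilyldiazomethane, −78 °C) gives buta-1,3-diyn-1-yl(trimethyl)silane F15;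
- syn hydrozirconation of the terminal alkyne with Cp2Zr(H)Cl followed by N-bromosuccinimide should give the (E)-bromide only.

## Further compounds

F1 | step 14 | but-3-en-1-yl 2,4,6-tri(propan-2-yl)benzoate | C=CCCOC(=O)c1c(C(C)C)cc(C(C)C)cc1C(C)C
F2 | step 14 | tert-butyl({(2S,3S)-1-[(2R,3R,5R,6S)-5-bromo-3-chloro-6-ethyloxan-2-yl]-3-(4,4,5,5-tetramethyl-1,3,2-dioxaborolan-2-yl)hex-5-en-2-yl}oxy)dimethylsilane | C=CC[C@H](B1OC(C)(C)C(C)(C)O1)[C@H](C[C@H]2O[C@@H](CC)[C@H](Br)C[C@H]2Cl)O[Si](C)(C)C(C)(C)C
F3 | step 14 | tert-butyl({(2S,3R)-1-[(2R,3R,5R,6S)-5-bromo-3-chloro-6-ethyloxan-2-yl]-3-chlorohex-5-en-2-yl}oxy)dimethylsilane | C=CC[C@@H](Cl)[C@H](C[C@H]1O[C@@H](CC)[C@H](Br)C[C@H]1Cl)O[Si](C)(C)C(C)(C)C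
F4 | step 14 | (2E,5R,6S)-7-[(2R,3R,5R,6S)-5-bromo-3-chloro-6-ethyloxan-2-yl]-6-[(tert-butyldimethylsilyl)oxy]-5-chlorohept-2-enal | O=C/C=C/C[C@@H](Cl)[C@H](C[C@H]1O[C@@H](CC)[C@H](Br)C[C@H]1Cl)O[Si](C)(C)C(C)(C)C
F5 | step 14 | tert-butyl({(2S,3R,5E)-1-[(2R,3R,5R,6S)-5-bromo-3-chloro-6-ethyloxan-2-yl]-3-chlorooct-5-en-7-yn-2-yl}oxy)dimethylsilane | C#C/C=C/C[C@@H](Cl)[C@H](C[C@H]1O[C@@H](CC)[C@H](Br)C[C@H]1Cl)O[Si](C)(C)C(C)(C)C
F6 | step 11 | 2-[(2R,3S,5S,6S)-3-{[(chloromethyl)sulfonyl]oxy}-6-ethyl-5-(methoxymethoxy)oxan-2-yl]acetaldehyde | O=CC[C@H]1O[C@@H](CC)[C@@H](OCOC)C[C@@H]1OS(=O)(=O)CCl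
F7 | step 11 | (2R,3S,5S,6S)-2-[(2R)-2-[(tert-butyldimethylsilyl)oxy]-2-(4,4,5,5-tetramethyl-1,3,2-dioxaborolan-2-yl)ethyl]-6-ethyl-5-(methoxymethoxy)oxan-3-yl chloromethanesulfonate | CC1(C)OB(OC1(C)C)[C@H](C[C@H]2O[C@@H](CC)[C@@H](OCOC)C[C@@H]2OS(=O)(=O)CCl)O[Si](C)(C)C(C)(C)C
F8 | step 11 | (2R,3S,5S,6S)-2-[(2R)-2-[(tert-butyldimethylsilyl)oxy]-2-(4,4,5,5-tetramethyl-1,3,2-dioxaborolan-2-yl)ethyl]-6-ethyl-5-hydroxyoxan-3-yl chloromethanesulfonate | CC1(C)OB(OC1(C)C)[C@H](C[C@H]2O[C@@H](CC)[C@@H](O)C[C@@H]2OS(=O)(=O)CCl)O[Si](C)(C)C(C)(C)C
F9 | step 11 | (2R,3S,5R,6S)-5-bromo-2-[(2R)-2-[(tert-butyldimethylsilyl)oxy]-2-(4,4,5,5-tetramethyl-1,3,2-dioxaborolan-2-yl)ethyl]-6-ethyloxan-3-yl chloromethanesulfonate | CC1(C)OB(OC1(C)C)[C@H](C[C@H]2O[C@@H](CC)[C@H](Br)C[C@@H]2OS(=O)(=O)CCl)O[Si](C)(C)C(C)(C)C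
F10 | step 15 | (2S,3S,5E)-1-[(2R,3R,5R,6S)-5-bromo-3-chloro-6-ethyloxan-2-yl]-2-[(tert-butyldimethylsilyl)oxy]-8-(trimethylsilyl)oct-5-en-7-yn-3-ol | C[Si](C)(C)C#C/C=C/C[C@H](O)[C@H](C[C@H]1O[C@@H](CC)[C@H](Br)C[C@H]1Cl)O[Si](C)(C)C(C)(C)C
F11 | step 9 | ethyl 2-[(2R,3S,5S,6S)-3-(acetyloxy)-6-ethyl-5-(methoxymethoxy)oxan-2-yl]acetate | CCOC(=O)C[C@H]1O[C@@H](CC)[C@@H](OCOC)C[C@@H]1OC(C)=O
F12 | step 9 | ethyl 2-[(2R,3S,5S,6S)-3-(acetyloxy)-6-ethyl-5-hydroxyoxan-2-yl]acetate | CCOC(=O)C[C@H]1O[C@@H](CC)[C@@H](O)C[C@@H]1OC(C)=O
F13 | step 9 | ethyl 2-[(2R,3S,5R,6S)-3-(acetyloxy)-5-bromo-6-ethyloxan-2-yl]acetate | CCOC(=O)C[C@H]1O[C@@H](CC)[C@H](Br)C[C@@H]1OC(C)=O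
F14 | step 9 | ethyl 2-[(2R,3S,5R,6S)-5-bromo-6-ethyl-3-hydroxyoxan-2-yl]acetate | CCOC(=O)C[C@H]1O[C@@H](CC)[C@H](Br)C[C@@H]1O
F15 | step 12 | buta-1,3-diyn-1-yl(trimethyl)silane | C#CC#C[Si](C)(C)C
A1 | alternative 1 | (1R)-1-(5-ethylfuran-2-yl)but-3-en-1-ol | CCc1ccc(o1)[C@H](O)CC=C
A2 | alternative 1 | (2R,6S)-6-ethyl-6-hydroxy-2-(prop-2-en-1-yl)-2H-pyran-3(6H)-one | C=CC[C@H]1O[C@@](O)(CC)C=CC1=O
A3 | alternative 2 | (1S)-3-[(tert-butyldiphenylsilyl)oxy]-1-[(2S,4R,5S)-4-bromo-5-ethyloxolan-2-yl]propyl chloromethanesulfonate | CC(C)(C)[Si](c1ccccc1)(c1ccccc1)OCC[C@H](OS(=O)(=O)CCl)[C@@H]1C[C@@H](Br)[C@H](CC)O1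
A4 | alternative 2 | bicyclic oxiranium chloromethanesulfonate formed from A3 (oxonium oxygen bridging C9 and C10 and bonded to C13) | CC(C)(C)[Si](c1ccccc1)(c1ccccc1)OCC[C@@H]1[C@@H]2C[C@@H](Br)[C@H](CC)[O+]12.[O-]S(=O)(=O)CCl
A5 | alternative 2 | {2-[(2R,3R,5R,6S)-5-bromo-3-chloro-6-ethyloxan-2-yl]ethoxy}(tert-butyl)diphenylsilane | CC(C)(C)[Si](c1ccccc1)(c1ccccc1)OCC[C@H]2O[C@@H](CC)[C@H](Br)C[C@H]2Cl
A6 | alternative 3 | ethyl (2E)-3-{[(3S,4S)-4-[(tert-butyldimethylsilyl)oxy]-6-oxohexan-3-yl]oxy}prop-2-enoate | CC[C@H](O/C=C/C(=O)OCC)[C@@H](O[Si](C)(C)C(C)(C)C)CC=O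
A7 | alternative 3 | ethyl 2-[(2R,3S,5S,6S)-5-[(tert-butyldimethylsilyl)oxy]-6-ethyl-3-hydroxyoxan-2-yl]acetate | CCOC(=O)C[C@H]1O[C@@H](CC)[C@@H](O[Si](C)(C)C(C)(C)C)C[C@@H]1O
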